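In the early minutes of this flask the first step relaxes with a half-life of 0.303 min, shorter than the partner's 0.96 min, and the fourth step's rate constant is larger still. So I freeze the split of the unreacted pool: substrate, open intermediate and dormant form.

substrate 23 mM; partner 18.4 mM; time 30 min

    substrate ⇌ open intermediate (K1 = 6.5, k1 = 0.033 s⁻¹)
    partner → second intermediate (k2 = 0.012 s⁻¹)
    open intermediate + second intermediate → target (k3 = 1.0 M⁻¹ s⁻¹)
    substrate ⇌ dormant form (K4 = 1.2, k4 = 0.47 s⁻¹)
    second intermediate → side product (k5 = 0.0052 s⁻¹)

- which holds at 30 min: what has brought the reaction to rest, or that it has not come to rest (all of the substrate has reacted / the partner has run out first / it is still moving)
- the target standing at 30 min, as a percentage of the substrate charged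
- the open intermediate standing at 30 min, as a percentage of the substrate charged

- the reaction counts as stopped when no species that holds the substrate changes by six tenths of a point or more over the second half of the time
- run time (flask): 30 min

Which numbers must I know well? The first and fourth rate constants set how fast the split forms, and they do not enter my reckoning. The partner's rate constant sets when the partner goes, its half-life being short against 30 min, and it does not enter either. A relative error in the two equilibrium constants reaches the split with weights 0.253 and 0.138. One in the third and fifth rate constants reaches the target with a weight of about 0.232. The partner charge reaches it about one for one and the substrate charge with a weight of about 0.768, so those two charges are the numbers to know well.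

With substrate counted as one, open intermediate 6.5 and dormant form 1.2, the part of the pool standing as open intermediate is

f = 0.747

I call this the open share. As fractions of the substrate charge, the partner, the limiting reagent, is worth e, and the selectivity factor of target over side product at full pool is B:

e = 0.800, B = 3.30

first pass, full pool: target = 0.614

second pass, mean pool 0.693: target = 55.7%

open intermediate = f × remaining pool = 33.1%

end: the partner has run out first

The forecast gives the partner has run out first, target 52% and open intermediate 36%, on these grounds: “leaving unreacted substrate frozen in its fast equilibrium with about three quarters as open intermediate”. Its target is lower than mine, and its open intermediate higher.

For this flask the simulation gives the partner has run out first, with 0% of the partner left, target 51.8% and open intermediate 36.0%.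

The open share times what the target did not take gives 36.0% for this flask. For the neighbour charged with 57 mM of substrate, it gives 54.6%, and that neighbour stands at 54.6%. In this flask 5.5% of the substrate stays unconverted because of the way back from open intermediate: with that way back removed, conversion of substrate goes from 94.5% to 100%.

The numbers were set for the occasion; the run is a simulation.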